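**Assumption.** 3-Bromo-4-iodophenol (10) is treated as a catalogue compound. Ring positions of all intermediates are given in flavanone numbering (O1, C2, C3, C4, C4a, C5–C8, C8a), also before ring C exists.

## Analysis of the target

The target 21 is a 5-deoxyflavanone. Benzene ring A is fused to the dihydropyran-4-one ring C (O1, C2, C3, C4, C4a, C8a), and C2 carries ring B, which is itself part of a 2,2-dimethylchroman attached through its C6. Ring A bears a free phenol at C7 and a prenyl group at C8, the carbon between O7 and O1; C5 and C6 are unsubstituted. C2 (S) is the only stereocentre, so nothing in the molecule can relay its configuration. It is benzylic to the para-alkoxy ring B and sits β to the C4 carbonyl through O1, so it is lost by E1cB opening of O1–C2 under base and by benzylic ionisation under strong acid. The prenyl alkene is sensitive to electrophiles, hydrogenation and acid (cyclisation onto the C7 hydroxyl), and the C3 hydrogens are acidic. The difficulty is to set and keep C2 and to place the prenyl group at C8 and not at C6. The strategy rests on O1: it is bonded to C8a of ring A and to C2 of ring C, and it can be read as the hydroxyl oxygen of a secondary C2 carbinol that is arylated at C8a. C2 then becomes the product of a ketone reduction, and C8a becomes a bromide carbon whose halogen, with O7, flanks C8 and makes that position the most acidic CH of ring A.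

## Retrosynthetic reasoning

**21 back to 20 and 19 (no skeletal bond cut).** The C7 phenol is masked as a methoxymethyl ether (20) and the C4 ketone is taken back to the carbinol (19). The acetal ether is the ortho-directing group needed earlier and leaves under mild acid, the one medium in which C2 of a flavanone is safe. Holding C4 as an alcohol until ring C exists removes the retro-aldol and dehydration channels of a β-hydroxy ketone. The forward steps are a neutral oxidation and an acetal cleavage.

**19 back to 18 (O1–C8a cut).** This is the defining disconnection. Cutting at C8a and not at C2 keeps the stereogenic C2–O bond intact, so the forward ring closure cannot invert or scramble C2. The open form 18 is a 1,3-diol in which only the 3S hydroxyl can reach C8a in a six-membered closure. The forward reaction has to form an aryl ether at a bromide flanked by two ortho substituents.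

**18 back to 17, then to 15 and 9 (C4–C4a cut).** Cutting the aryl–carbinol bond separates ring A from the chiral three-carbon piece and makes the route convergent. The carbinol centre it creates is later oxidised, so no control is needed there. A cut at C3–C4 (aldol) was not taken because it would leave C2 as a ketone to be reduced next to a free hydroxyl that competes with catalyst control. The forward step needs an aryl nucleophile 16 at C4a that keeps the neighbouring bromide; this is why 15 carries iodine at C4a, which exchanges selectively.

**15 back to 11 and 12, and 11 back to 10 (C8–CH2 bond of the prenyl group cut).** In 11 the hydrogen at C8 lies between bromine and the acetal oxygen and is the most acidic on the ring, so deprotonation (13) and copper-mediated allylic substitution (14 with 12) place the prenyl group without any C6 isomer. The halogen pattern comes from 10.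

**9 back to 7, 6 and 5 (C2–H bond).** The aldehyde 9 is the silyl-protected, partially reduced form of the β-hydroxy ester 6, and 6 is the hydrogenation product of the β-keto ester 5. This puts the only stereocentre of the target on chelation-controlled hydrogenation of an aryl β-keto ester, before any fragile functionality is present.

**5 back to 3 and 4 (C3–C4 cut).** A crossed Claisen condensation of the methyl ketone 3 with the carbonate 4 supplies the carbon that becomes C4.

**3 back to 1 and 2.** The dihydropyran ring of the ring B chroman is opened at its aryl C–C and O–C bonds, leading to the phenol 1 and the diene 2, which are joined by acid-mediated annulation.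

## Alternatives that were turned down

**Alternative 1:** Ring A is built from acyclic pieces by cutting C8a–C8, C7–C6, C6–C5 and C4a–C8a, which leads to the diazo enone A2 and the siloxyalkyne A3. In the forward key step, irradiation of A2 triggers a Wolff rearrangement to a vinylketene. The ketene adds A3 in a (2+2) cycloaddition, and the cyclobutenone opens (four electrons) and recloses (six electrons) to the phenol A1. In its favour, the prenyl group arrives as the alkyne substituent, so its position at C8 is fixed by construction; O7 and O1 come out differentiated, and no metalation next to halogens is needed. On this point it is stronger than the chosen route. Against it, ring A of the target is a plain tetrasubstituted benzene that can be had from a dihalophenol in two steps, whereas A2 and A3 each need several steps and the key step needs photochemistry of a diazo compound. More seriously, A1 is only a masked ortho-hydroxyacetophenone: ring C and C2 are still to be made, by condensation and an enantioselective oxa-Michael closure, which is reversible through the same E1cB opening that racemises flavanones. The chosen strategy offers a stereocentre set by ketone hydrogenation and a ring closure that cannot touch it, in fewer steps.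

**Alternative 2:** The C3–C4 bond is cut as the double bond of a 4-silyloxy-2H-chromene, leading to the diene A5, in which O1–C2 and the C2 stereocentre already exist. In the forward key step, the second-generation Hoveyda–Grubbs catalyst joins the C2 vinyl group to the silyl enol ether on C4a and gives A4. In its favour, the closure is neutral, it takes place away from the crowded C8a, and the product holds C4 at the ketone level without an oxidation; on the ease of ring closure it is as strong as or stronger than an O-arylation at a doubly ortho-substituted bromide. Against it, C2 in A5 is at once benzylic to a para-alkoxy ring, allylic and attached to an aryloxide leaving group, so ionisation with ion-pair return can erode the configuration. A4, a 2-aryl-2H-chromene, can open thermally by a six-electron retro-electrocyclisation to an ortho-quinone methide and reclose, which scrambles C2. The prenyl alkene cannot be carried through metathesis, so A4 holds bromine at C8 and the prenyl group must be introduced late by cross-coupling on a base-sensitive flavanone, with its own α/γ ambiguity. The chosen strategy offers a saturated, never allylic C2 carbinol and a prenyl group in place from the second step of the ring A branch.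

**Alternative 3:** C4a–C4, C4–C3 and O1–C2 are cut together, leading to the iodophenol A7, the alkyne A8 and a one-carbon carbonyl source. In the forward key step, PdCl2(PPh3)2 and diethylamine effect a carbonylative Sonogashira coupling followed by amine-mediated six-membered oxa-Michael closure to the flavone A6. In its favour, it is the most convergent plan: three bonds and ring C form in one operation, and the flat intermediates cannot eliminate or epimerise. On convergence and on step count to the ring system it is stronger than the chosen route. Against it, A6 is at the wrong oxidation level. C2=C3 must be reduced enantioselectively to reach 20, in a vinylogous ester that resists conjugate reduction, with over-reduction at C4 and the prenyl alkene as competitors. The only stereocentre would then depend on the least predictable step, at the end of the route. Five-membered closure to an aurone is a further competitor in the annulation. The chosen strategy gives up some convergence and in return fixes C2 early on a simple ketone and keeps every later step stereoretentive.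

Key step: step 10

## Route

**Step 1**
Reactants: 1 4-hydroxyacetophenone; 2 isoprene
Product: 3 1-(2,2-dimethylchroman-6-yl)ethanone
Conditions: 2 (1.5 equiv), 85% H3PO4, xylene, 35 °C
Reagents that add atoms: none
Why: Acid-mediated phenol–diene chroman annulation: Friedel–Crafts prenylation ortho to the hydroxyl, then Markovnikov hydroalkoxylation of the new alkene; the para position is blocked by the acetyl group, which also disfavours a second alkylation.

**Step 2**
Reactants: 3 1-(2,2-dimethylchroman-6-yl)ethanone; 4 dimethyl carbonate
Product: 5 methyl 3-(2,2-dimethylchroman-6-yl)-3-oxopropanoate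
Conditions: NaH (2.5 equiv), 4 (3 equiv), THF, reflux; then aq. HCl, 0 °C
Reagents that add atoms: none
Why: Crossed Claisen condensation of a methyl ketone enolate with a non-enolisable carbonate; deprotonation of the acidic β-keto ester as it forms drives the equilibrium.

**Step 3**
Reactants: 5 methyl 3-(2,2-dimethylchroman-6-yl)-3-oxopropanoate
Product: 6 methyl (3S)-3-(2,2-dimethylchroman-6-yl)-3-hydroxypropanoate
Conditions: H2 (50 atm), RuCl2[(R)-BINAP] (0.5 mol%), MeOH, 40 °C
Reagents that add atoms: none
Why: Noyori asymmetric hydrogenation of a β-keto ester: the substrate chelates ruthenium through both carbonyls and the (R)-diphosphine exposes the ketone face that leads to the carbinol of S configuration (S because the aryl group outranks the CH2CO2Me arm); this step sets the only stereocentre of the target.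

**Step 4**
Reactants: 6 methyl (3S)-3-(2,2-dimethylchroman-6-yl)-3-hydroxypropanoate
Product: 7 methyl (3S)-3-(tert-butyldimethylsilyloxy)-3-(2,2-dimethylchroman-6-yl)propanoate
Conditions: TBSCl, imidazole, DMF, rt
Reagents that add atoms: tert-butyldimethylsilyl chloride, CC(C)(C)[Si](C)(C)Cl
Why: Standard silylation of a secondary alcohol; masking the benzylic hydroxyl prevents retro-aldol cleavage and alkoxide-driven elimination in the hydride and Grignard steps.

**Step 5**
Reactants: 7 methyl (3S)-3-(tert-butyldimethylsilyloxy)-3-(2,2-dimethylchroman-6-yl)propanoate
Product: 9 (3S)-3-(tert-butyldimethylsilyloxy)-3-(2,2-dimethylchroman-6-yl)propanal, via aluminium hemiacetal 8 (not isolated)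
Conditions: i-Bu2AlH (DIBAL-H, 1.1 equiv), CH2Cl2, −78 °C; MeOH, then aq. potassium sodium tartrate
Reagents that add atoms: none
Why: Partial reduction of an ester: the tetrahedral aluminium alkoxide persists at −78 °C and releases the aldehyde only on work-up; the stereocentre is not involved and the crude aldehyde is used at once to avoid β-elimination.

**Step 6**
Reactants: 10 3-bromo-4-iodophenol
Product: 11 2-bromo-1-iodo-4-(methoxymethoxy)benzene
Conditions: MeOCH2Cl, i-Pr2NEt, CH2Cl2, 0 °C → rt
Reagents that add atoms: chloromethyl methyl ether, COCCl
Why: O-alkylation of the phenol to its methoxymethyl ether, which later directs metalation and is removed under mild acid.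

**Step 7**
Reactants: 11 2-bromo-1-iodo-4-(methoxymethoxy)benzene; 12 prenyl bromide
Product: 15 2-bromo-1-iodo-4-(methoxymethoxy)-3-(3-methylbut-2-enyl)benzene, via aryllithium 13 (not isolated), via arylcopper 14 (not isolated)
Conditions: LiN(i-Pr)2 (LDA, 1.1 equiv), THF, −78 °C; CuBr·SMe2 (1.1 equiv), −78 °C; 12 (1.3 equiv), −78 → −20 °C
Reagents that add atoms: none
Why: Directed ortho-metalation: the hydrogen between bromine and the acetal oxygen is the most acidic on the ring, the amide base does not exchange with the iodide, and at −78 °C the ortho-bromo aryllithium does not lose LiBr. Transmetalation to the arylcopper and allylic substitution at the unhindered CH2 terminus of 12 then give the linear prenyl group.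

**Step 8**
Reactants: 15 2-bromo-1-iodo-4-(methoxymethoxy)-3-(3-methylbut-2-enyl)benzene; 9 (3S)-3-(tert-butyldimethylsilyloxy)-3-(2,2-dimethylchroman-6-yl)propanal
Product: 17 (1RS,3S)-1-[2-bromo-4-(methoxymethoxy)-3-(3-methylbut-2-enyl)phenyl]-3-(tert-butyldimethylsilyloxy)-3-(2,2-dimethylchroman-6-yl)propan-1-ol, via aryl Grignard reagent 16 (not isolated)
Conditions: 15 (1.2 equiv), i-PrMgCl·LiCl (1.1 equiv), THF, −40 °C; then 9 (1.0 equiv), −40 → −10 °C; aq. NH4Cl
Reagents that add atoms: none
Why: Iodine–magnesium exchange is much faster at C–I than at C–Br, and the ortho-bromoarylmagnesium species is stable at these temperatures; its 1,2-addition to the aldehyde forms the C4–C4a bond. The new carbinol centre forms as a mixture of epimers under weak 1,3-induction, which does not matter because it is oxidised in step 11.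

**Step 9**
Reactants: 17 (1RS,3S)-1-[2-bromo-4-(methoxymethoxy)-3-(3-methylbut-2-enyl)phenyl]-3-(tert-butyldimethylsilyloxy)-3-(2,2-dimethylchroman-6-yl)propan-1-ol
Product: 18 (1RS,3S)-1-[2-bromo-4-(methoxymethoxy)-3-(3-methylbut-2-enyl)phenyl]-3-(2,2-dimethylchroman-6-yl)propane-1,3-diol
Conditions: Bu4NF (TBAF), THF, 0 °C → rt
Reagents that add atoms: none
Why: Fluoride cleavage of the silyl ether; the basic, non-ionising medium leaves both benzylic C–O bonds, the acetal and the alkene untouched.

**Step 10 (key step)**
Reactants: 18 (1RS,3S)-1-[2-bromo-4-(methoxymethoxy)-3-(3-methylbut-2-enyl)phenyl]-3-(2,2-dimethylchroman-6-yl)propane-1,3-diol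
Product: 19 (2S,4RS)-2-(2,2-dimethylchroman-6-yl)-7-(methoxymethoxy)-8-(3-methylbut-2-enyl)chroman-4-ol
Conditions: CuI (10 mol%), 3,4,7,8-tetramethyl-1,10-phenanthroline (20 mol%), Cs2CO3 (2 equiv), toluene (0.05 M), 110 °C, Ar
Reagents that add atoms: none
Why: This is an intramolecular Ullmann-type C–O coupling; the closest known reaction type is the copper-catalysed O-arylation of secondary alcohols by aryl bromides that closes chromans from 3-(2-bromoaryl)propanols. Carbonate and ligated monovalent copper turn the 3S hydroxyl into a copper alkoxide, the C8a–Br bond is activated at the metal (oxidative addition to an aryl trivalent copper species or its halogen-atom-transfer equivalent), and C–O reductive elimination forms O1–C8a and returns the catalyst. Ring C closes in a six-membered mode, formally 6-exo at C8a because the departing bromide lies outside the new ring, by way of a seven-membered cupracycle. No stereocentre is created: C2 keeps the S configuration from step 3 because none of its bonds is broken, and C4 remains a mixture of epimers. The step needs selectivity between the two hydroxyls and against intermolecular arylation; the C4 hydroxyl could only close a four-membered ring, so ring size decides, and the tether together with moderate dilution favours closure over oligomerisation. The bromide is flanked by the prenyl group and the side chain, which slows its activation, but intramolecular delivery of the alkoxide and the electron-rich phenanthroline ligand offset this, and the C7 acetal oxygen is meta to the bromide and does not deactivate it. Keeping C4 as a carbinol excludes the retro-aldol and E1cB pathways that a β-hydroxy ketone would follow under carbonate at this temperature. The prenyl alkene and the acetal are inert to these basic, non-oxidising conditions.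

**Step 11**
Reactants: 19 (2S,4RS)-2-(2,2-dimethylchroman-6-yl)-7-(methoxymethoxy)-8-(3-methylbut-2-enyl)chroman-4-ol
Product: 20 (2S)-2-(2,2-dimethylchroman-6-yl)-7-(methoxymethoxy)-8-(3-methylbut-2-enyl)chroman-4-one
Conditions: Dess–Martin periodinane, pyridine, CH2Cl2, 0 °C → rt
Reagents that add atoms: none
Why: Dess–Martin oxidation of a secondary benzylic alcohol under buffered conditions; both C4 epimers converge on one ketone, and the absence of strong base avoids retro-oxa-Michael opening at C2.

**Step 12**
Reactants: 20 (2S)-2-(2,2-dimethylchroman-6-yl)-7-(methoxymethoxy)-8-(3-methylbut-2-enyl)chroman-4-one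
Product: 21 euchrenone a17, (2S)-2-(2,2-dimethylchroman-6-yl)-7-hydroxy-8-(3-methylbut-2-enyl)chroman-4-one
Conditions: 3 M aq. HCl–MeOH (1:4), 40 °C
Reagents that add atoms: none
Why: Acid-catalysed transacetalisation of the aryl methoxymethyl ether to methanol; flavanones epimerise through base-induced ring opening and not readily in dilute acid, and short exposure at moderate temperature should spare the prenyl group.

## Compound list

1 | 4-hydroxyacetophenone | CC(=O)c1ccc(O)cc1 | starting material
2 | isoprene (2-methylbuta-1,3-diene) | C=CC(C)=C | starting material
3 | 1-(2,2-dimethylchroman-6-yl)ethanone | CC(=O)c1ccc2c(c1)CCC(C)(C)O2 | intermediate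
4 | dimethyl carbonate | COC(=O)OC | starting material
5 | methyl 3-(2,2-dimethylchroman-6-yl)-3-oxopropanoate | COC(=O)CC(=O)c1ccc2c(c1)CCC(C)(C)O2 | intermediate
6 | methyl (3S)-3-(2,2-dimethylchroman-6-yl)-3-hydroxypropanoate | COC(=O)C[C@H](O)c1ccc2c(c1)CCC(C)(C)O2 | intermediate
7 | methyl (3S)-3-(tert-butyldimethylsilyloxy)-3-(2,2-dimethylchroman-6-yl)propanoate | COC(=O)C[C@H](O[Si](C)(C)C(C)(C)C)c1ccc2c(c1)CCC(C)(C)O2 | intermediate
8 | diisobutylaluminium hemiacetal of 7 (epimers at the hemiacetal carbon) | COC(O[Al](CC(C)C)CC(C)C)C[C@H](O[Si](C)(C)C(C)(C)C)c1ccc2c(c1)CCC(C)(C)O2 | intermediate (not isolated)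
9 | (3S)-3-(tert-butyldimethylsilyloxy)-3-(2,2-dimethylchroman-6-yl)propanal | O=CC[C@H](O[Si](C)(C)C(C)(C)C)c1ccc2c(c1)CCC(C)(C)O2 | intermediate
10 | 3-bromo-4-iodophenol | Oc1ccc(I)c(Br)c1 | starting material
11 | 2-bromo-1-iodo-4-(methoxymethoxy)benzene | COCOc1ccc(I)c(Br)c1 | intermediate
12 | prenyl bromide (1-bromo-3-methylbut-2-ene) | CC(C)=CCBr | starting material
13 | [2-bromo-3-iodo-6-(methoxymethoxy)phenyl]lithium | [Li]c1c(OCOC)ccc(I)c1Br | intermediate (not isolated)
14 | [2-bromo-3-iodo-6-(methoxymethoxy)phenyl]copper | [Cu]c1c(OCOC)ccc(I)c1Br | intermediate (not isolated)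
15 | 2-bromo-1-iodo-4-(methoxymethoxy)-3-(3-methylbut-2-enyl)benzene | CC(C)=CCc1c(OCOC)ccc(I)c1Br | intermediate
16 | [2-bromo-4-(methoxymethoxy)-3-(3-methylbut-2-enyl)phenyl]magnesium chloride (LiCl complex) | CC(C)=CCc1c(OCOC)ccc([Mg]Cl)c1Br | intermediate (not isolated)
17 | (1RS,3S)-1-[2-bromo-4-(methoxymethoxy)-3-(3-methylbut-2-enyl)phenyl]-3-(tert-butyldimethylsilyloxy)-3-(2,2-dimethylchroman-6-yl)propan-1-ol | CC(C)=CCc1c(OCOC)ccc(C(O)C[C@H](O[Si](C)(C)C(C)(C)C)c2ccc3c(c2)CCC(C)(C)O3)c1Br | intermediate
18 | (1RS,3S)-1-[2-bromo-4-(methoxymethoxy)-3-(3-methylbut-2-enyl)phenyl]-3-(2,2-dimethylchroman-6-yl)propane-1,3-diol | CC(C)=CCc1c(OCOC)ccc(C(O)C[C@H](O)c2ccc3c(c2)CCC(C)(C)O3)c1Br | intermediate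
19 | (2S,4RS)-2-(2,2-dimethylchroman-6-yl)-7-(methoxymethoxy)-8-(3-methylbut-2-enyl)chroman-4-ol | CC(C)=CCc1c(OCOC)ccc2c1O[C@H](c1ccc3c(c1)CCC(C)(C)O3)CC2O | intermediate
20 | (2S)-2-(2,2-dimethylchroman-6-yl)-7-(methoxymethoxy)-8-(3-methylbut-2-enyl)chroman-4-one | CC(C)=CCc1c(OCOC)ccc2c1O[C@H](c1ccc3c(c1)CCC(C)(C)O3)CC2=O | intermediate
21 | euchrenone a17, (2S)-2-(2,2-dimethylchroman-6-yl)-7-hydroxy-8-(3-methylbut-2-enyl)chroman-4-one | CC(C)=CCc1c(O)ccc2c1O[C@H](c1ccc3c(c1)CCC(C)(C)O3)CC2=O | target

## Step count and least certain steps

Total step count: 12. Longest linear sequence: 10 steps (steps 1–5 and 8–12, from 1); the ring A branch (steps 6 and 7) joins at step 8.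

**Step 10 (key step).** The most likely failure is slow activation of the C8a–Br bond between two ortho substituents, so that protodebromination or slow degradation of the dialkoxide outruns ring closure; the free benzylic C4 hydroxyl next to the bromide may also hold copper in an unproductive chelate. The fallback sets out from 17 and returns at 19. It leaves only the C2 hydroxyl free and moves to a palladium cycle (oxidative addition to zerovalent palladium, alkoxide exchange, C–O reductive elimination from divalent palladium).
- The free hydroxyl of 17 is acylated (pivaloyl chloride, pyridine, DMAP) to (1RS,3S)-1-[2-bromo-4-(methoxymethoxy)-3-(3-methylbut-2-enyl)phenyl]-3-(tert-butyldimethylsilyloxy)-3-(2,2-dimethylchroman-6-yl)propyl pivalate F1.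
- The silyl ether is removed with Bu4NF buffered by AcOH to give (1RS,3S)-1-[2-bromo-4-(methoxymethoxy)-3-(3-methylbut-2-enyl)phenyl]-3-(2,2-dimethylchroman-6-yl)-3-hydroxypropyl pivalate F2.
- Ring C is closed with Pd(OAc)2, 2-(di-tert-butylphosphino)-1,1′-binaphthyl and Cs2CO3 in toluene at 80 °C to (2S,4RS)-2-(2,2-dimethylchroman-6-yl)-7-(methoxymethoxy)-8-(3-methylbut-2-enyl)chroman-4-yl pivalate F3.
- The ester is cleaved with i-Bu2AlH at −78 °C to give 19.

**Step 7.** The most likely failure is loss of LiBr from the ortho-bromo aryllithium (aryne formation) or iodine scrambling while the slow transfer to the hindered arylcopper is awaited, together with attack at the tertiary terminus of the allyl system. The fallback sets out from 11 and returns at 15. The same metalation is quenched at −78 °C with allyl bromide, which reacts fast and has no regiochemical ambiguity, to give 3-allyl-2-bromo-1-iodo-4-(methoxymethoxy)benzene F4. Cross-metathesis with 2-methylbut-2-ene (second-generation Grubbs catalyst, CH2Cl2, 40 °C) then turns the allyl into the prenyl group of 15.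

**Step 8.** The most likely failure is loss of magnesium halide from 16 to an aryne if the exchange needs warming (the iodide is para to the donor oxygen, which slows exchange), or deprotonation of the enolisable aldehyde followed by β-elimination of silanolate. The fallback sets out from 15 and 9 and returns at 17. It is a Nozaki–Hiyama–Kishi coupling (CrCl2 in excess, catalytic NiCl2, DMF, rt): zerovalent nickel inserts into C–I in preference to C–Br, and the aryl group passes to trivalent chromium, which is non-basic and does not eliminate. No new compound arises.

**Step 1.** The most likely failure is sluggish ring alkylation of the acetyl-deactivated phenol, with oligomerisation of the diene and arrest at open-chain prenylated stages. The fallback sets out from 1 and returns at 3.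
- O-alkylation of 1 with 3-chloro-3-methylbut-1-yne (K2CO3, KI, acetone, reflux) gives 1-[4-(2-methylbut-3-yn-2-yloxy)phenyl]ethanone F5.
- Thermal propargyl Claisen rearrangement, hydrogen shift and six-electron ring closure (N,N-diethylaniline, 190 °C) give 1-(2,2-dimethyl-2H-chromen-6-yl)ethanone F6.
- Hydrogenation of the chromene double bond (H2, Pd/C, EtOAc) gives 3.

**Step 12.** The most likely failure is acid-triggered addition of the freed C7 hydroxyl to the neighbouring prenyl alkene, or erosion at C2 by reversible opening of ring C on prolonged exposure to protic acid. The fallback sets out from 20 and returns at 21. It replaces solvolysis by an aprotic silyl exchange: Et3SiOTf and 2,2′-bipyridyl in CH2Cl2 at 0 °C convert the aryl acetal directly into (2S)-2-(2,2-dimethylchroman-6-yl)-8-(3-methylbut-2-enyl)-7-(triethylsilyloxy)chroman-4-one F7. The silyl ether is then cleaved with HF·pyridine in THF at 0 °C.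

## Further compounds

F1 | step 10 | (1RS,3S)-1-[2-bromo-4-(methoxymethoxy)-3-(3-methylbut-2-enyl)phenyl]-3-(tert-butyldimethylsilyloxy)-3-(2,2-dimethylchroman-6-yl)propyl pivalate | CC(C)=CCc1c(OCOC)ccc(C(OC(=O)C(C)(C)C)C[C@H](O[Si](C)(C)C(C)(C)C)c2ccc3c(c2)CCC(C)(C)O3)c1Br
F2 | step 10 | (1RS,3S)-1-[2-bromo-4-(methoxymethoxy)-3-(3-methylbut-2-enyl)phenyl]-3-(2,2-dimethylchroman-6-yl)-3-hydroxypropyl pivalate | CC(C)=CCc1c(OCOC)ccc(C(OC(=O)C(C)(C)C)C[C@H](O)c2ccc3c(c2)CCC(C)(C)O3)c1Br
F3 | step 10 | (2S,4RS)-2-(2,2-dimethylchroman-6-yl)-7-(methoxymethoxy)-8-(3-methylbut-2-enyl)chroman-4-yl pivalate | CC(C)=CCc1c(OCOC)ccc2c1O[C@H](c1ccc3c(c1)CCC(C)(C)O3)CC2OC(=O)C(C)(C)C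
F4 | step 7 | 3-allyl-2-bromo-1-iodo-4-(methoxymethoxy)benzene | C=CCc1c(OCOC)ccc(I)c1Br
F0 | step 8 | none | none
F5 | step 1 | 1-[4-(2-methylbut-3-yn-2-yloxy)phenyl]ethanone | CC(=O)c1ccc(OC(C)(C)C#C)cc1
F6 | step 1 | 1-(2,2-dimethyl-2H-chromen-6-yl)ethanone | CC(=O)c1ccc2c(c1)C=CC(C)(C)O2
F7 | step 12 | (2S)-2-(2,2-dimethylchroman-6-yl)-8-(3-methylbut-2-enyl)-7-(triethylsilyloxy)chroman-4-one | CC(C)=CCc1c(O[Si](CC)(CC)CC)ccc2c1O[C@H](c1ccc3c(c1)CCC(C)(C)O3)CC2=O
A1 | alternative 1 | 6-(2-methyl-1,3-dioxolan-2-yl)-2-(3-methylbut-2-enyl)-3-(triisopropylsilyloxy)phenol | CC(C)=CCc1c(O[Si](C(C)C)(C(C)C)C(C)C)ccc(C2(C)OCCO2)c1O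
A2 | alternative 1 | (E)-1-diazo-4-(2-methyl-1,3-dioxolan-2-yl)but-3-en-2-one | CC1(/C=C/C(=O)C=[N+]=[N-])OCCO1
A3 | alternative 1 | triisopropyl[(5-methylhex-4-en-1-ynyl)oxy]silane | CC(C)=CCC#CO[Si](C(C)C)(C(C)C)C(C)C
A4 | alternative 2 | (S)-8-bromo-4-(tert-butyldimethylsilyloxy)-2-(2,2-dimethylchroman-6-yl)-7-(triisopropylsilyloxy)-2H-chromene | Brc1c(O[Si](C(C)C)(C(C)C)C(C)C)ccc2c1O[C@H](c1ccc3c(c1)CCC(C)(C)O3)C=C2O[Si](C)(C)C(C)(C)C
A5 | alternative 2 | (S)-{2-bromo-6-[1-(tert-butyldimethylsilyloxy)vinyl]-3-(triisopropylsilyloxy)phenyl} 1-(2,2-dimethylchroman-6-yl)prop-2-enyl ether | Brc1c(O[Si](C(C)C)(C(C)C)C(C)C)ccc(C(=C)O[Si](C)(C)C(C)(C)C)c1O[C@H](c1ccc2c(c1)CCC(C)(C)O2)C=C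
A6 | alternative 3 | 2-(2,2-dimethylchroman-6-yl)-7-(methoxymethoxy)-8-(3-methylbut-2-enyl)chromen-4-one | CC(C)=CCc1c(OCOC)ccc2c1OC(c1ccc3c(c1)CCC(C)(C)O3)=CC2=O
A7 | alternative 3 | 6-iodo-3-(methoxymethoxy)-2-(3-methylbut-2-enyl)phenol | CC(C)=CCc1c(OCOC)ccc(I)c1O
A8 | alternative 3 | 6-ethynyl-2,2-dimethylchroman | C#Cc1ccc2c(c1)CCC(C)(C)O2
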